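The pyrrole ring is disconnected at the C3–C4 bond. Amino acetal 1 adds to alkyne diester 2 to give enamine 3, whose N1–C2(CO2Me)=C3 unit is an α-amino acrylate with nucleophilic C3 and whose N1–C5–C4 arm ends in a masked aldehyde. In one acid-mediated operation C3 attacks C4, the five-membered ring closes and two methanols are lost, giving the aromatic 1-methylpyrrole-2,3-diester. The C3 carboxyl so installed stands in for the bromine that is hardest to introduce: after C4/C5 bromination it is unmasked selectively and replaced by ipso-bromodecarboxylation, and saponification of the C2 ester then gives the target.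

Key step: step 2

Remark: the target is achiral; ring atoms are numbered as in the target (N1, C2 bearing the carboxyl, C3–C5). Enamine 3 is drawn as the (E)-isomer expected from a secondary amine and an acetylenic diester, and either alkene geometry would converge in step 2.

Step 1
Reactants: 1 (methylamino)acetaldehyde dimethyl acetal (2,2-dimethoxy-N-methylethanamine); 2 dimethyl acetylenedicarboxylate (dimethyl but-2-ynedioate)
Product: 3 dimethyl (E)-2-[(2,2-dimethoxyethyl)(methyl)amino]but-2-enedioate
Conditions: 1 (1.0 equiv) added to 2 (1.0 equiv), CH2Cl2, 0 °C → rt; concentrate, use crude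
Reagents that add atoms: none
Why: Aza-Michael (conjugate) addition of a secondary amine to the doubly activated alkyne is fast without catalyst and should give the push–pull enamine with the acetal untouched, since the medium is neutral and anhydrous.

Step 2
Reactants: 3 dimethyl (E)-2-[(2,2-dimethoxyethyl)(methyl)amino]but-2-enedioate
Product: 5 dimethyl 1-methyl-1H-pyrrole-2,3-dicarboxylate, via 4-methoxy-4,5-dihydropyrrole diester 4 (not isolated)
Conditions: anhydrous CF3CO2H–CH2Cl2 (1:4), 0 °C → rt (40 °C if slow); NaHCO3 work-up
Reagents that add atoms: none
Why: Acid protonates an acetal oxygen and expels methanol to give an oxocarbenium ion at C4, held through C5 on N1; C3, the β-carbon of the N1–C2=C3 enamine, attacks it to form the C3–C4 bond, loss of the C3 proton gives 4, and acid-promoted elimination of the second methanol aromatises the ring to 5. The closest known reaction type is the acid-mediated cyclisation of N-(2,2-dialkoxyethyl) enaminones and enamino esters to pyrroles, an intramolecular enamine–oxocarbenium aldol-type condensation related to the Pomeranz–Fritsch cyclisation. The single ring closes in a 5-exo-trig mode at the C4=O+ bond with the C2=C3 bond inside the new ring (formally 5-(enolendo)-exo-trig), a closure that is well established for this enamine–acetal class and is made irreversible by aromatisation. No stereocentre survives: C4 of 4 is formed as a racemate and is destroyed on elimination, and the alkene geometry of 3 is irrelevant because C3 becomes a ring carbon. The step needs C-cyclisation to beat enamine hydrolysis and intermolecular condensation; only C3 can reach the tethered cation in a five-membered transition state, and anhydrous acid at moderate dilution keeps water and bimolecular pathways out. The C2 (α) and C3 (β) esters emerge electronically distinct, which the endgame uses.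

Step 3
Reactants: 5 dimethyl 1-methyl-1H-pyrrole-2,3-dicarboxylate; 6 bromine
Product: 8 dimethyl 4,5-dibromo-1-methyl-1H-pyrrole-2,3-dicarboxylate, via 5-bromo diester 7 (not isolated)
Conditions: Br2 (2.3 equiv), AcOH, rt → 50 °C; aq. Na2S2O3
Reagents that add atoms: bromine, BrBr
Why: Electrophilic aromatic bromination should take C5 (the α-position, not conjugated with the C3 ester) first and C4 on warming with excess bromine, these being the only ring C–H positions, and the diester ring is stable to the HBr formed.

Step 4
Reactants: 8 dimethyl 4,5-dibromo-1-methyl-1H-pyrrole-2,3-dicarboxylate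
Product: 9 4,5-dibromo-2-(methoxycarbonyl)-1-methyl-1H-pyrrole-3-carboxylic acid
Conditions: 96% H2SO4, 20 → 40 °C; then ice–water
Reagents that add atoms: water, O
Why: Ester cleavage in concentrated sulfuric acid runs through an acylium ion (AAC1 hydrolysis), and by the classical selectivity of pyrrole polyesters (β-esters cleaved by concentrated H2SO4, α-esters by alkali, as for diethyl 3,5-dimethylpyrrole-2,4-dicarboxylate) the C3 ester, whose carbonyl is the more basic vinylogous carbamate of N1, should ionise preferentially and give the β-acid on quench, while the fully substituted ring cannot be sulfonated.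

Step 5
Reactants: 9 4,5-dibromo-2-(methoxycarbonyl)-1-methyl-1H-pyrrole-3-carboxylic acid; 6 bromine
Product: 11 methyl 3,4,5-tribromo-1-methyl-1H-pyrrole-2-carboxylate, via sodium carboxylate 10 (not isolated)
Conditions: NaHCO3 (1.2 equiv), H2O–1,4-dioxane, rt; then Br2 (1.1 equiv), 0 °C → rt; aq. Na2S2O3
Reagents that add atoms: bromine, BrBr; sodium hydrogen carbonate, [Na+].OC([O-])=O (sodium of 10 only)
Why: Ipso-bromodecarboxylation (ionic, Hunsdiecker-type halodecarboxylation of a pyrrolecarboxylate) should occur because C3 is the only ring carbon carrying an electrofuge: electrophilic bromine adds there to give a σ-complex stabilised by N1 through C2, which loses CO2 irreversibly, while the C2 ester cannot leave and C4/C5 are already brominated.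

Step 6
Reactants: 11 methyl 3,4,5-tribromo-1-methyl-1H-pyrrole-2-carboxylate
Product: 13 3,4,5-tribromo-1-methyl-1H-pyrrole-2-carboxylic acid, via lithium carboxylate 12 (not isolated)
Conditions: LiOH·H2O (3 equiv), THF–MeOH–H2O, 50 °C; then 1 M HCl, 0 °C, pH 2
Reagents that add atoms: lithium hydroxide, [Li+].[OH-]
Why: BAC2 saponification of the one remaining, hindered methyl ester followed by cold acidification should deliver the acid, since the ring C–Br bonds are inert to hydroxide and the electron-poor tribromo acid should resist protodecarboxylation at this pH.

Compound list
1 | (methylamino)acetaldehyde dimethyl acetal (2,2-dimethoxy-N-methylethanamine) | CNCC(OC)OC | starting material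
2 | dimethyl acetylenedicarboxylate (dimethyl but-2-ynedioate) | COC(=O)C#CC(=O)OC | starting material
3 | dimethyl (E)-2-[(2,2-dimethoxyethyl)(methyl)amino]but-2-enedioate | COC(=O)/C=C(/N(C)CC(OC)OC)C(=O)OC | intermediate
4 | dimethyl 4-methoxy-1-methyl-4,5-dihydro-1H-pyrrole-2,3-dicarboxylate (racemic, not isolated) | COC1CN(C)C(C(=O)OC)=C1C(=O)OC | intermediate
5 | dimethyl 1-methyl-1H-pyrrole-2,3-dicarboxylate | COC(=O)c1ccn(C)c1C(=O)OC | intermediate
6 | bromine | BrBr | starting material
7 | dimethyl 5-bromo-1-methyl-1H-pyrrole-2,3-dicarboxylate (not isolated) | COC(=O)c1cc(Br)n(C)c1C(=O)OC | intermediate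
8 | dimethyl 4,5-dibromo-1-methyl-1H-pyrrole-2,3-dicarboxylate | COC(=O)c1c(Br)c(Br)n(C)c1C(=O)OC | intermediate
9 | 4,5-dibromo-2-(methoxycarbonyl)-1-methyl-1H-pyrrole-3-carboxylic acid | COC(=O)c1c(C(=O)O)c(Br)c(Br)n1C | intermediate
10 | sodium 4,5-dibromo-2-(methoxycarbonyl)-1-methyl-1H-pyrrole-3-carboxylate (not isolated) | [Na+].[O-]C(=O)c1c(Br)c(Br)n(C)c1C(=O)OC | intermediate
11 | methyl 3,4,5-tribromo-1-methyl-1H-pyrrole-2-carboxylate | COC(=O)c1c(Br)c(Br)c(Br)n1C | intermediate
12 | lithium 3,4,5-tribromo-1-methyl-1H-pyrrole-2-carboxylate (not isolated) | [Li+].[O-]C(=O)c1c(Br)c(Br)c(Br)n1C | intermediate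
13 | 3,4,5-tribromo-1-methyl-1H-pyrrole-2-carboxylic acid | Cn1c(Br)c(Br)c(Br)c1C(=O)O | target

Total step count: 6. Longest linear sequence: 6 steps (1 and 2 to 13).

Steps most likely to fail

Step 2. Adventitious water could hydrolyse the enamine or unmask the aldehyde, so that cleavage and intermolecular condensation outrun attack by the electron-poor C3; C-protonation of the enamine could also stall ring closure. The fallback is a Hantzsch-type annulation that builds the same ring intermolecularly and closes it at N1–C5. It sets out from 2: methylamine (2 M in THF, 0 °C) should add to give dimethyl (Z)-2-(methylamino)but-2-enedioate F1, a hydrogen-bonded N–H enamine that tolerates water. Heating F1 with aqueous chloroacetaldehyde and NaHCO3 in EtOH (60 °C) should join C3 to the aldehyde carbon and N1 to the chloromethyl carbon and dehydrate, coming back to the route at 5.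

Step 4. The two esters might not be discriminated: ionisation of the C2 ester as well, or participation of the neighbouring ester leading on to the diacid or its anhydride, would erode the selectivity. A sluggish substrate would also need temperatures at which the α-carboxyl is lost. The fallback differentiates the carboxyls through the cyclic anhydride, using the opposite, nucleophile-based preference for the C2 carbonyl. It sets out from 8: exhaustive saponification (NaOH, aq. MeOH, reflux; HCl) should give 4,5-dibromo-1-methyl-1H-pyrrole-2,3-dicarboxylic acid F2. Dehydration with (CF3CO)2O in CH2Cl2 should give the cyclic anhydride 2,3-dibromo-1-methyl-1H-furo[3,4-b]pyrrole-4,6-dione F3. Methanol should open F3 at the carbonyl on C2, because the carbonyl on C3 is deactivated as a vinylogous carbamate of N1, coming back to the route at 9.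

Step 5. Ipso attack at the electron-poor, doubly flanked C3 may be slow, so that conversion stalls while hypobromite degrades the ring or the ester is hydrolysed. The fallback separates decarboxylation from bromination. It sets out from 9: protodecarboxylation (Ag2CO3 cat., AcOH cat., DMSO, 120 °C) should give methyl 4,5-dibromo-1-methyl-1H-pyrrole-2-carboxylate F4. Ordinary electrophilic bromination of the freed C3–H (Br2, AcOH, 60 °C) should then come back to the route at 11.

Further compounds
F1 | step 2 | dimethyl (Z)-2-(methylamino)but-2-enedioate | CN/C(=C\C(=O)OC)C(=O)OC
F2 | step 4 | 4,5-dibromo-1-methyl-1H-pyrrole-2,3-dicarboxylic acid | Cn1c(Br)c(Br)c(C(=O)O)c1C(=O)O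
F3 | step 4 | 2,3-dibromo-1-methyl-1H-furo[3,4-b]pyrrole-4,6-dione (4,5-dibromo-1-methylpyrrole-2,3-dicarboxylic anhydride) | Cn1c(Br)c(Br)c2C(=O)OC(=O)c12
F4 | step 5 | methyl 4,5-dibromo-1-methyl-1H-pyrrole-2-carboxylate | COC(=O)c1cc(Br)c(Br)n1C
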